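**Retrosynthetic overview**
- The target comes from its bis(silyl ether) by desilylation. Ring A (prenyl) and ring B (diol) are closed together, in the penultimate step, by a two-fold intramolecular McMurry coupling (C5=C6 and C5′=C6′) of an acyclic 5,6:5′,6′-seco tetraketone.
- The tetraketone comes from ketal removal after two successive Claisen–Schmidt condensations (C7=C8, C7′=C8′) of crocetin dialdehyde with two α,α-dimethyl methyl ketones.
- The two ketones come from Wittig (prenyl) or Wittig plus cross-metathesis (bis-silyloxy side chain) of two enantiomeric keto aldehydes. These arise from one organocatalytic Mukaiyama–Michael addition (C1–C2 bond, C2 stereocentre) run with the two catalyst antipodes (2R and 2′S).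
- The common enal comes from cross-metathesis of ketal-protected hex-5-en-2-one with crotonaldehyde.

Locants follow carotenoid numbering of the target (C1 gem-dimethyl carbon, C2 stereocentre, C5=C6 ring alkene, C7=C8 first chain alkene; primed locants for the diol half). Read from the SMILES, the target is 2R (prenyl ring), 2′S (diol ring), all-E.

Assumption: crocetin dialdehyde is bought as a catalogue carotenoid building block (it is the costliest input); the facial sense of the imidazolidinone catalyst is taken from its known additions of carbon nucleophiles to (E)-alk-2-enals, and if it proves reversed the two catalyst antipodes change places between steps 4 and 6.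

**Step 1**
Reactants: 1 hex-5-en-2-one
Product: 2 2-(but-3-en-1-yl)-2-methyl-1,3-dioxolane
Conditions: HOCH2CH2OH (1.5 equiv), p-TsOH·H2O (1 mol%), toluene, reflux, Dean–Stark
Reagents that add atoms: ethylene glycol, OCCO
Why: Acid-catalysed ketalisation with azeotropic removal of water masks the future C5 carbonyl so that later only the C6 acetyl group can enolise.

**Step 2**
Reactants: 2 2-(but-3-en-1-yl)-2-methyl-1,3-dioxolane; 3 (E)-but-2-enal (3 equiv)
Product: 4 (E)-5-(2-methyl-1,3-dioxolan-2-yl)pent-2-enal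
Conditions: second-generation Hoveyda–Grubbs catalyst [RuCl2(=CH-C6H4-2-OiPr)(H2IMes)] (2 mol%), CH2Cl2, 40 °C
Reagents that add atoms: none
Why: Olefin cross-metathesis of a terminal alkene with crotonaldehyde gives the E-enal selectively, with propene loss as the driving force.

**Step 3**
Reactants: 5 3-methylbutan-2-one
Product: 6 2-methyl-3-(trimethylsilyloxy)but-2-ene
Conditions: Me3SiCl, NaI, Et3N, MeCN, 25 °C; fractional distillation
Reagents that add atoms: chlorotrimethylsilane, C[Si](C)(C)Cl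
Why: Silylation under equilibrating conditions (Me3SiI formed in the flask) favours the more substituted, tetrasubstituted silyl enol ether, which is freed from the minor isomer by distillation.

**Step 4**
Reactants: 4 (E)-5-(2-methyl-1,3-dioxolan-2-yl)pent-2-enal; 6 2-methyl-3-(trimethylsilyloxy)but-2-ene (3 equiv)
Product: 7 (3R)-4,4-dimethyl-3-[2-(2-methyl-1,3-dioxolan-2-yl)ethyl]-5-oxohexanal
Conditions: (2S,5S)-5-benzyl-2-tert-butyl-3-methylimidazolidin-4-one (20 mol%), 2,4-dinitrobenzoic acid (20 mol%), t-BuOH/i-PrOH 5:1, −20 °C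
Reagents that add atoms: none
Why: Iminium-catalysed Mukaiyama–Michael addition (known for ketone silyl enol ethers and enals, here extended to a tetrasubstituted donor): the catalyst shields one face of the E-iminium ion of 4, so 6 adds to the Re face of C-β and sets C2 as R next to the new quaternary C1.

**Step 5**
Reactants: 7 (3R)-4,4-dimethyl-3-[2-(2-methyl-1,3-dioxolan-2-yl)ethyl]-5-oxohexanal
Product: 8 (4R)-3,3,7-trimethyl-4-[2-(2-methyl-1,3-dioxolan-2-yl)ethyl]oct-6-en-2-one
Conditions: i-PrPPh3I, n-BuLi, THF, 0 °C; then 7, −78 to 20 °C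
Reagents that add atoms: isopropyltriphenylphosphonium iodide, CC(C)[P+](c1ccccc1)(c1ccccc1)c1ccccc1.[I-]
Why: Wittig olefination with a non-stabilised ylide takes the aldehyde far faster than the hindered α-quaternary ketone and gives the prenyl group (two identical methyls, no E/Z issue) without touching C2.

**Step 6**
Reactants: 4 (E)-5-(2-methyl-1,3-dioxolan-2-yl)pent-2-enal; 6 2-methyl-3-(trimethylsilyloxy)but-2-ene (3 equiv)
Product: 9 (3S)-4,4-dimethyl-3-[2-(2-methyl-1,3-dioxolan-2-yl)ethyl]-5-oxohexanal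
Conditions: (2R,5R)-5-benzyl-2-tert-butyl-3-methylimidazolidin-4-one (20 mol%), 2,4-dinitrobenzoic acid (20 mol%), t-BuOH/i-PrOH 5:1, −20 °C
Reagents that add atoms: none
Why: The same iminium-catalysed Mukaiyama–Michael addition with the mirror-image catalyst delivers the donor to the Si face of C-β and sets the C2′ stereocentre as S.

**Step 7**
Reactants: 9 (3S)-4,4-dimethyl-3-[2-(2-methyl-1,3-dioxolan-2-yl)ethyl]-5-oxohexanal
Product: 10 (4S)-3,3-dimethyl-4-[2-(2-methyl-1,3-dioxolan-2-yl)ethyl]hept-6-en-2-one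
Conditions: MePPh3Br, n-BuLi, THF, 0 °C; then 9 (1.05 equiv ylide), −78 to 0 °C
Reagents that add atoms: methyltriphenylphosphonium bromide, C[P+](c1ccccc1)(c1ccccc1)c1ccccc1.[Br-]
Why: Wittig methylenation is chemoselective for the aldehyde over the hindered ketone at low temperature with one equivalent of ylide and gives the allyl handle for metathesis.

**Step 8**
Reactants: 11 2-methylidenepropane-1,3-diol
Product: 12 1,3-bis(tert-butyldimethylsilyloxy)-2-methylidenepropane
Conditions: t-BuMe2SiCl (2.2 equiv), imidazole, DMF, 20 °C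
Reagents that add atoms: tert-butyldimethylsilyl chloride, CC(C)(C)[Si](C)(C)Cl
Why: Standard silylation protects both primary allylic hydroxyls for the basic, acidic and reductive steps that follow.

**Step 9**
Reactants: 10 (4S)-3,3-dimethyl-4-[2-(2-methyl-1,3-dioxolan-2-yl)ethyl]hept-6-en-2-one; 12 1,3-bis(tert-butyldimethylsilyloxy)-2-methylidenepropane (3 equiv)
Product: 13 (4S)-8-(tert-butyldimethylsilyloxy)-7-[(tert-butyldimethylsilyloxy)methyl]-3,3-dimethyl-4-[2-(2-methyl-1,3-dioxolan-2-yl)ethyl]oct-6-en-2-one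
Conditions: second-generation Hoveyda–Grubbs catalyst [RuCl2(=CH-C6H4-2-OiPr)(H2IMes)] (5 mol%), CH2Cl2, 40 °C
Reagents that add atoms: none
Why: Olefin cross-metathesis of the terminal alkene with the 1,1-disubstituted alkene, driven by ethene loss, gives a trisubstituted alkene whose two identical substituents remove any E/Z question.

**Step 10**
Reactants: 8 (4R)-3,3,7-trimethyl-4-[2-(2-methyl-1,3-dioxolan-2-yl)ethyl]oct-6-en-2-one; 14 crocetin dialdehyde, (2E,4E,6E,8E,10E,12E,14E)-2,6,11,15-tetramethylhexadeca-2,4,6,8,10,12,14-heptaenedial (4 equiv)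
Product: 15 (20R)-all-E-2,6,11,15,19,19,23-heptamethyl-20-[2-(2-methyl-1,3-dioxolan-2-yl)ethyl]-18-oxotetracosa-2,4,6,8,10,12,14,16,22-nonaenal
Conditions: KOH (0.5 equiv), EtOH/THF 1:2, 20 °C, argon, dark; excess 14 recovered
Reagents that add atoms: none
Why: Claisen–Schmidt (crossed aldol) condensation: 8 enolises only at its acetyl CH3, 14 has no α-hydrogen, loss of water from the aldol gives the E-enone (C7=C8), and the excess of dialdehyde keeps the reaction at one end.

**Step 11**
Reactants: 15 (20R)-enone aldehyde; 13 (4S)-bis(silyloxy) ketone (1.5 equiv)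
Product: 16 bis-enone bis-dioxolane (all-E, 2R,2′S): C6 and C6′ ketones conjugated to the C7–C7′ nonaene bridge, C5 and C5′ carbonyls as 1,3-dioxolanes, prenyl at C2, 4-silyloxy-3-(silyloxymethyl)but-2-enyl at C2′
Conditions: KOH (0.5 equiv), EtOH/THF 1:2, 20 °C, argon, dark
Reagents that add atoms: none
Why: A second Claisen–Schmidt condensation at the remaining aldehyde forms C7′=C8′ as the E-enone with loss of water, and the enone of 15 cannot enolise because its α′ carbon is quaternary.

**Step 12**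
Reactants: 16 bis-enone bis-dioxolane
Product: 17 tetraketone (all-E, 2R,2′S; 5,6:5′,6′-seco form of 18 with methyl ketones at C5 and C5′ and enones at C6 and C6′)
Conditions: PPTS (0.2 equiv), acetone/H2O 10:1, 40 °C, dark
Reagents that add atoms: water, O
Why: Mild acid-catalysed ketal hydrolysis frees both methyl ketones while the primary silyl ethers and the polyene dione survive.

**Step 13**
Reactants: 17 tetraketone
Product: 18 bis(tert-butyldimethylsilyl) ether of the target (all-E, 2R,2′S)
Conditions: TiCl3(DME)1.5 (16 equiv), Zn–Cu couple (48 equiv), pyridine (8 equiv), DME, reflux; 17 added over 30 h (final 1 mM), argon, dark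
Reagents that add atoms: none
Why: Proposed new method: two-fold intramolecular McMurry carbonyl coupling, in which each C6 dienone (the more easily reduced carbonyl) is bound as its ketyl on low-valent titanium four atoms from its C5 methyl ketone, so C5–C6 pinacolate formation is a favoured six-ring closure and deoxygenation gives the tetrasubstituted ring alkene of ring A and ring B in the same operation; the closest known reaction types are the intramolecular keto–ketone McMurry cyclisation to 1,2-dialkylcyclohexenes and the McMurry coupling of polyene carbonyl compounds (retinal to β-carotene), and no stereocentre is formed or touched.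

**Step 14**
Reactants: 18 bis(tert-butyldimethylsilyl) ether of the target
Product: 19 CNP0213288.1 (target; all-E, 2R,2′S)
Conditions: Bu4NF (3 equiv), THF, 0 to 20 °C, dark
Reagents that add atoms: none
Why: Fluoride-induced desilylation releases the two primary allylic alcohols without affecting the polyene or the stereocentres.

**Compound list**
1 | hex-5-en-2-one | CC(=O)CCC=C | starting material
2 | 2-(but-3-en-1-yl)-2-methyl-1,3-dioxolane | CC1(CCC=C)OCCO1 | intermediate
3 | (E)-but-2-enal | C/C=C/C=O | starting material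
4 | (E)-5-(2-methyl-1,3-dioxolan-2-yl)pent-2-enal | O=C/C=C/CCC1(C)OCCO1 | intermediate
5 | 3-methylbutan-2-one | CC(=O)C(C)C | starting material
6 | 2-methyl-3-(trimethylsilyloxy)but-2-ene | CC(O[Si](C)(C)C)=C(C)C | intermediate
7 | (3R)-4,4-dimethyl-3-[2-(2-methyl-1,3-dioxolan-2-yl)ethyl]-5-oxohexanal | O=CC[C@H](C(C)(C)C(C)=O)CCC1(C)OCCO1 | intermediate
8 | (4R)-3,3,7-trimethyl-4-[2-(2-methyl-1,3-dioxolan-2-yl)ethyl]oct-6-en-2-one | CC(C)=CC[C@H](C(C)(C)C(C)=O)CCC1(C)OCCO1 | intermediate
9 | (3S)-4,4-dimethyl-3-[2-(2-methyl-1,3-dioxolan-2-yl)ethyl]-5-oxohexanal | O=CC[C@@H](C(C)(C)C(C)=O)CCC1(C)OCCO1 | intermediate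
10 | (4S)-3,3-dimethyl-4-[2-(2-methyl-1,3-dioxolan-2-yl)ethyl]hept-6-en-2-one | C=CC[C@@H](C(C)(C)C(C)=O)CCC1(C)OCCO1 | intermediate
11 | 2-methylidenepropane-1,3-diol | C=C(CO)CO | starting material
12 | 1,3-bis(tert-butyldimethylsilyloxy)-2-methylidenepropane | C=C(CO[Si](C)(C)C(C)(C)C)CO[Si](C)(C)C(C)(C)C | intermediate
13 | (4S)-8-(tert-butyldimethylsilyloxy)-7-[(tert-butyldimethylsilyloxy)methyl]-3,3-dimethyl-4-[2-(2-methyl-1,3-dioxolan-2-yl)ethyl]oct-6-en-2-one | CC(C)(C)[Si](C)(C)OCC(CO[Si](C)(C)C(C)(C)C)=CC[C@@H](C(C)(C)C(C)=O)CCC1(C)OCCO1 | intermediate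
14 | crocetin dialdehyde, (2E,4E,6E,8E,10E,12E,14E)-2,6,11,15-tetramethylhexadeca-2,4,6,8,10,12,14-heptaenedial | O=C/C(C)=C/C=C/C(C)=C/C=C/C=C(C)/C=C/C=C(C)/C=O | starting material
15 | (20R)-all-E-2,6,11,15,19,19,23-heptamethyl-20-[2-(2-methyl-1,3-dioxolan-2-yl)ethyl]-18-oxotetracosa-2,4,6,8,10,12,14,16,22-nonaenal | CC(C)=CC[C@@H](CCC1(C)OCCO1)C(C)(C)C(=O)/C=C/C(C)=C/C=C/C(C)=C/C=C/C=C(C)/C=C/C=C(C)/C=O | intermediate
16 | bis-enone bis-dioxolane (all-E, 2R,2′S; 6,6′-dioxo, C5 and C5′ carbonyls as dioxolanes) | CC(C)=CC[C@@H](CCC1(C)OCCO1)C(C)(C)C(=O)/C=C/C(C)=C/C=C/C(C)=C/C=C/C=C(C)/C=C/C=C(C)/C=C/C(=O)C(C)(C)[C@H](CC=C(CO[Si](C)(C)C(C)(C)C)CO[Si](C)(C)C(C)(C)C)CCC2(C)OCCO2 | intermediate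
17 | tetraketone (all-E, 2R,2′S; 5,6:5′,6′-seco form of 18) | CC(C)=CC[C@@H](CCC(C)=O)C(C)(C)C(=O)/C=C/C(C)=C/C=C/C(C)=C/C=C/C=C(C)/C=C/C=C(C)/C=C/C(=O)C(C)(C)[C@H](CC=C(CO[Si](C)(C)C(C)(C)C)CO[Si](C)(C)C(C)(C)C)CCC(C)=O | intermediate
18 | bis(tert-butyldimethylsilyl) ether of the target (all-E, 2R,2′S) | CC(C)=CC[C@H]1CCC(C)=C(/C=C/C(C)=C/C=C/C(C)=C/C=C/C=C(C)/C=C/C=C(C)/C=C/C2=C(C)CC[C@@H](CC=C(CO[Si](C)(C)C(C)(C)C)CO[Si](C)(C)C(C)(C)C)C2(C)C)C1(C)C | intermediate
19 | CNP0213288.1 (all-E, 2R,2′S) | CC(C)=CC[C@H]1CCC(C)=C(/C=C/C(C)=C/C=C/C(C)=C/C=C/C=C(C)/C=C/C=C(C)/C=C/C2=C(C)CC[C@@H](CC=C(CO)CO)C2(C)C)C1(C)C | target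

**Step count**
Total: 14 steps (including the two reagent preparations, steps 3 and 8).
Longest linear sequence: 9 steps (1, 2, 6, 7, 9, 11, 12, 13, 14, from hex-5-en-2-one).

**Three steps most likely to fail, with fallbacks**

Step 13 (double ring closure). The main danger is two-electron reduction of the diketone that is conjugated through the whole chain, giving a retro-type bis-enolate instead of ketyl coupling; loss of the allylic silyl ethers on hot titanium is a second danger. The fallback sets out from 17 and returns to the route at 18. It makes the C5–C6 bonds and removes the oxygen atoms in separate, mild operations, though the SmI2 pinacol step shares the over-reduction risk. SmI2/HMPA in THF at −78 °C closes both rings by ketyl pinacol coupling to the bis(cis-5,6-diol), the 5,6,5′,6′-tetrahydroxy-5,6,5′,6′-tetrahydro bis(silyl ether) F5. Thiophosgene/DMAP converts it into the 5,6:5′,6′-bis(cyclic thionocarbonate) F6. Corey–Winter fragmentation with 1,3-dimethyl-2-phenyl-1,3,2-diazaphospholidine at 40 °C then gives 18.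

Step 4 (and its mirror image, step 6). The tetrasubstituted silyl enol ether may add too slowly or with poor enantioselectivity when a quaternary carbon is formed next to the new stereocentre. The fallback sets out from 4 and returns at 7 (or at 9 with the mirror-image ligand). NaBH4/CeCl3·7H2O reduces 4 to the allylic alcohol (E)-5-(2-methyl-1,3-dioxolan-2-yl)pent-2-en-1-ol F1. Methyl chloroformate/pyridine gives methyl (E)-5-(2-methyl-1,3-dioxolan-2-yl)pent-2-en-1-yl carbonate F2. Branch-selective allylic alkylation of 6 with F2, catalysed by [Ir(cod)Cl]2 and a chiral phosphoramidite with CsF/ZnF2 activation, forms the C1–C2 bond and gives (4R)-3,3-dimethyl-4-[2-(2-methyl-1,3-dioxolan-2-yl)ethyl]hex-5-en-2-one F3, or with the antipodal ligand its (4S)-enantiomer F4. Aldehyde-selective Wacker oxidation of the vinyl group (PdCl2(PhCN)2, CuCl2, AgNO2, t-BuOH/MeNO2, O2) then gives 7 from F3 and 9 from F4.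

Step 9 (cross-metathesis with the hindered 1,1-disubstituted alkene). The bis(silyloxymethyl) alkene may be too hindered, leaving mostly the homodimer of 10. The fallback sets out from 9 and returns at 13; it builds the side chain by carbonyl condensation and bypasses 10 and 12. Knoevenagel condensation of 9 with dimethyl malonate (piperidine/AcOH) gives the alkylidene malonate, dimethyl 2-{(3S)-4,4-dimethyl-3-[2-(2-methyl-1,3-dioxolan-2-yl)ethyl]-5-oxohexylidene}propanedioate F7. i-Bu2AlH at −78 °C reduces both esters and the ketone to the triol, (5S)-2-(hydroxymethyl)-6,6-dimethyl-5-[2-(2-methyl-1,3-dioxolan-2-yl)ethyl]oct-2-ene-1,7-diol F8. t-BuMe2SiCl/imidazole silylates the two primary allylic hydroxyls selectively to give the bis(silyl ether) secondary alcohol F9. Dess–Martin oxidation of the remaining hindered secondary alcohol gives 13.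

**Further compounds**
F1 | step 4 | (E)-5-(2-methyl-1,3-dioxolan-2-yl)pent-2-en-1-ol | OC/C=C/CCC1(C)OCCO1
F2 | step 4 | methyl (E)-5-(2-methyl-1,3-dioxolan-2-yl)pent-2-en-1-yl carbonate | COC(=O)OC/C=C/CCC1(C)OCCO1
F3 | step 4 | (4R)-3,3-dimethyl-4-[2-(2-methyl-1,3-dioxolan-2-yl)ethyl]hex-5-en-2-one | C=C[C@H](C(C)(C)C(C)=O)CCC1(C)OCCO1
F4 | step 4 | (4S)-3,3-dimethyl-4-[2-(2-methyl-1,3-dioxolan-2-yl)ethyl]hex-5-en-2-one | C=C[C@@H](C(C)(C)C(C)=O)CCC1(C)OCCO1
F5 | step 13 | bis(cis-5,6-diol): 5,6,5′,6′-tetrahydroxy-5,6,5′,6′-tetrahydro derivative of 18 (carbinol configurations not assigned) | CC(C)=CC[C@H]1CCC(C)(O)C(O)(/C=C/C(C)=C/C=C/C(C)=C/C=C/C=C(C)/C=C/C=C(C)/C=C/C2(O)C(C)(O)CC[C@@H](CC=C(CO[Si](C)(C)C(C)(C)C)CO[Si](C)(C)C(C)(C)C)C2(C)C)C1(C)C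
F6 | step 13 | 5,6:5′,6′-bis(cyclic thionocarbonate) of F5 | CC(C)=CC[C@H]1CCC2(C)OC(=S)OC2(/C=C/C(C)=C/C=C/C(C)=C/C=C/C=C(C)/C=C/C=C(C)/C=C/C23OC(=S)OC3(C)CC[C@@H](CC=C(CO[Si](C)(C)C(C)(C)C)CO[Si](C)(C)C(C)(C)C)C2(C)C)C1(C)C
F7 | step 9 | dimethyl 2-{(3S)-4,4-dimethyl-3-[2-(2-methyl-1,3-dioxolan-2-yl)ethyl]-5-oxohexylidene}propanedioate | COC(=O)C(=CC[C@@H](C(C)(C)C(C)=O)CCC1(C)OCCO1)C(=O)OC
F8 | step 9 | (5S)-2-(hydroxymethyl)-6,6-dimethyl-5-[2-(2-methyl-1,3-dioxolan-2-yl)ethyl]oct-2-ene-1,7-diol (C7 carbinol epimers) | OCC(CO)=CC[C@@H](C(C)(C)C(C)O)CCC1(C)OCCO1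
F9 | step 9 | (4S)-8-(tert-butyldimethylsilyloxy)-7-[(tert-butyldimethylsilyloxy)methyl]-3,3-dimethyl-4-[2-(2-methyl-1,3-dioxolan-2-yl)ethyl]oct-6-en-2-ol (C2 carbinol epimers) | CC(C)(C)[Si](C)(C)OCC(CO[Si](C)(C)C(C)(C)C)=CC[C@@H](C(C)(C)C(C)O)CCC1(C)OCCO1
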